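**Plan**

- Retrosynthesis: the three benzyl ethers, the C3–OMe bond and the C3–O bond are removed first, which leads back to a 3-unsubstituted flavone. Ring C is then cut at C4a–C4, C4–C3 and O1–C2.
- Enabling feature: C4 is a lone carbonyl carbon joining C4a to the C3=C2 unit that carries ring B. C4a lies between the two oxygen-bearing carbons C5 and C8a of the fully substituted ring A. Ring C therefore falls apart into a symmetric 2-iodoresorcinol, carbon monoxide and an arylacetylene.
- Forward, ring A: 2,6-dimethoxyphenol is benzylated, dibrominated, doubly borylated, oxidised to the resorcinol and iodinated at its only CH.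
- Forward, ring C: it is closed in one carbonylative coupling–cyclisation that also brings in ring B.
- Finish: 5-O-benzylation, C3 hydroxylation by lithiation–borate–peroxide, O-methylation and global hydrogenolysis.
- Stereochemistry: the target has no stereocentre and no stereogenic double bond, so nothing has to be controlled.

Key step: step 6

Assumption: 2,6-dimethoxyphenol and 1-(benzyloxy)-4-ethynylbenzene are taken as catalogue compounds and carbon monoxide as cylinder gas.

**Route**

Step 1
Reactants: 1 2,6-dimethoxyphenol
Product: 2 2-(benzyloxy)-1,3-dimethoxybenzene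
Conditions: BnBr, K2CO3, DMF, 60 °C
Reagents that add atoms: benzyl bromide, BrCc1ccccc1
Why: Williamson etherification of the phenoxide on a benzylic bromide masks the future C7 oxygen with a group that survives every later step and leaves by hydrogenolysis at the end.

Step 2
Reactants: 2 2-(benzyloxy)-1,3-dimethoxybenzene
Product: 3 3-(benzyloxy)-1,5-dibromo-2,4-dimethoxybenzene
Conditions: NBS (2.1 equiv), MeCN, 0 °C to rt, dark
Reagents that add atoms: N-bromosuccinimide, O=C1CCC(=O)N1Br
Why: Electrophilic aromatic bromination should take the two equivalent positions that are each ortho to one methoxy group and para to the other, because the third CH is activated only by the twisted central benzyloxy group, as in the dibromination of 1,2,3-trimethoxybenzene.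

Step 3
Reactants: 3 3-(benzyloxy)-1,5-dibromo-2,4-dimethoxybenzene
Product: 4 2,2'-[5-(benzyloxy)-4,6-dimethoxy-1,3-phenylene]bis(4,4,5,5-tetramethyl-1,3,2-dioxaborolane)
Conditions: B2pin2 (2.5 equiv), PdCl2(dppf) (5 mol %; dppf = 1,1'-bis(diphenylphosphino)ferrocene), KOAc, 1,4-dioxane, 90 °C
Reagents that add atoms: bis(pinacolato)diboron, CC1(C)OB(OC1(C)C)B1OC(C)(C)C(C)(C)O1
Why: Twofold Miyaura borylation of aryl bromides that each carry only one ortho substituent is standard and turns both C–Br bonds into C–B bonds without touching the ethers.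

Step 4
Reactants: 4 2,2'-[5-(benzyloxy)-4,6-dimethoxy-1,3-phenylene]bis(4,4,5,5-tetramethyl-1,3,2-dioxaborolane)
Product: 5 5-(benzyloxy)-4,6-dimethoxybenzene-1,3-diol
Conditions: 30% aq H2O2, NaOH (2.2 equiv), THF/H2O, 0 °C to rt, under argon
Reagents that add atoms: hydrogen peroxide, OO
Why: Ipso oxidation of arylboronates by hydroperoxide (1,2-aryl shift from boron to oxygen, then hydrolysis) should give the symmetric resorcinol, which is kept under inert gas and carried on promptly because of its electron richness.

Step 5
Reactants: 5 5-(benzyloxy)-4,6-dimethoxybenzene-1,3-diol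
Product: 6 5-(benzyloxy)-2-iodo-4,6-dimethoxybenzene-1,3-diol
Conditions: NIS (1.0 equiv), MeCN, −20 to 0 °C, dark
Reagents that add atoms: N-iodosuccinimide, O=C1CCC(=O)N1I
Why: Electrophilic aromatic iodination can only occur at the single ring CH, which lies between the two activating hydroxyls, and the mild non-acidic reagent should avoid protodeiodination and oxidation.

Step 6
Reactants: 6 5-(benzyloxy)-2-iodo-4,6-dimethoxybenzene-1,3-diol; 7 1-(benzyloxy)-4-ethynylbenzene; 8 carbon monoxide
Product: 11 7,4'-bis(benzyloxy)-5-hydroxy-6,8-dimethoxyflavone, via hydroxyaryl ynone 9 (not isolated), via diethylamino enone 10 (not isolated)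
Conditions: CO (20 bar), PdCl2(dppf) (5 mol %), Et2NH, 120 °C, autoclave
Reagents that add atoms: diethylamine, CCNCC (its atoms sit only in intermediate 10 and leave again on ring closure; product 11 contains only atoms of 6, 7 and 8)
Why: Reduction of PdCl2(dppf) in the amine gives zerovalent palladium, which adds oxidatively to the aryl iodide of 6; migratory insertion of CO gives the acyl complex, and copper-free transfer of the acetylide of 7 followed by reductive elimination releases ynone 9 with C4a–C4 and C4–C3 in place. Diethylamine then adds to the alkyne carbon that becomes C2, giving enaminone 10, and an ortho hydroxyl attacks that same carbon in a 6-endo-trig addition–elimination that expels the amine, forms O1–C2 and closes ring C. The closest known reaction type is the palladium-catalysed carbonylative Sonogashira annulation of ortho-iodophenols with terminal alkynes to flavones. No stereocentre is formed. Carbonylation must outrun direct alkynylation and benzofuran closure, which the CO pressure and the electron-rich aryl group favour, and six-membered closure must beat 5-exo aurone formation, which the secondary amine secures by converting the ynone to the enaminone before the phenol attacks. Regiochemistry is not in question because the two hydroxyls flanking the iodide are equivalent, the unused one ending as the chelated C5 phenol.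

Step 7
Reactants: 11 7,4'-bis(benzyloxy)-5-hydroxy-6,8-dimethoxyflavone
Product: 12 5,7,4'-tris(benzyloxy)-6,8-dimethoxyflavone
Conditions: BnBr, K2CO3, KI (cat.), DMF, 70 °C
Reagents that add atoms: benzyl bromide, BrCc1ccccc1
Why: Williamson etherification of the chelated C5 phenol under forcing carbonate conditions removes the acidic proton that would interfere with C3 metalation and adds a group that leaves together with the other two benzyl ethers.

Step 8
Reactants: 12 5,7,4'-tris(benzyloxy)-6,8-dimethoxyflavone
Product: 15 5,7,4'-tris(benzyloxy)-3-hydroxy-6,8-dimethoxyflavone, via 3-lithioflavone 13 (not isolated), via dimethyl flavon-3-ylboronate 14 (not isolated)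
Conditions: LiN(iPr)2 (1.3 equiv), THF, −78 °C; B(OMe)3, −78 to 0 °C; AcOH, 30% aq H2O2, 0 °C to rt
Reagents that add atoms: hydrogen peroxide, OO (the C3 oxygen of 15); trimethyl borate, COB(OC)OC (boron and methoxy groups of 14 only); lithium diisopropylamide, CC(C)N([Li])C(C)C (lithium of 13 only)
Why: Carbonyl-directed deprotonation of the C3–H of a fully O-protected flavone gives a vinyllithium that is trapped as the boronate and oxidised by peroxide with 1,2-migration from boron to oxygen, a lithiation–borylation–oxidation sequence established for 5-O-protected flavones.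

Step 9
Reactants: 15 5,7,4'-tris(benzyloxy)-3-hydroxy-6,8-dimethoxyflavone
Product: 16 5,7,4'-tris(benzyloxy)-3,6,8-trimethoxyflavone
Conditions: MeI, K2CO3, acetone, reflux
Reagents that add atoms: iodomethane, CI
Why: Williamson O-methylation finds only one free hydroxyl, the acidic enolic 3-OH, so no selectivity question arises.

Step 10
Reactants: 16 5,7,4'-tris(benzyloxy)-3,6,8-trimethoxyflavone
Product: 17 5,7,4'-trihydroxy-3,6,8-trimethoxyflavone (CNP0291409.0)
Conditions: H2 (1 atm), 10% Pd/C, EtOAc/MeOH, rt
Reagents that add atoms: none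
Why: Catalytic hydrogenolysis cleaves the three benzyl aryl ethers while the methyl ethers and the tetrasubstituted C2=C3 bond of the chromone should stay intact at ambient pressure.

**Compound list**

1 | 2,6-dimethoxyphenol | COc1cccc(OC)c1O | starting material
2 | 2-(benzyloxy)-1,3-dimethoxybenzene | COc1cccc(OC)c1OCc1ccccc1 | intermediate
3 | 3-(benzyloxy)-1,5-dibromo-2,4-dimethoxybenzene | COc1c(Br)cc(Br)c(OC)c1OCc1ccccc1 | intermediate
4 | 2,2'-[5-(benzyloxy)-4,6-dimethoxy-1,3-phenylene]bis(4,4,5,5-tetramethyl-1,3,2-dioxaborolane) | COc1c(B2OC(C)(C)C(C)(C)O2)cc(B2OC(C)(C)C(C)(C)O2)c(OC)c1OCc1ccccc1 | intermediate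
5 | 5-(benzyloxy)-4,6-dimethoxybenzene-1,3-diol | COc1c(O)cc(O)c(OC)c1OCc1ccccc1 | intermediate
6 | 5-(benzyloxy)-2-iodo-4,6-dimethoxybenzene-1,3-diol | COc1c(O)c(I)c(O)c(OC)c1OCc1ccccc1 | intermediate
7 | 1-(benzyloxy)-4-ethynylbenzene | C#Cc1ccc(OCc2ccccc2)cc1 | starting material
8 | carbon monoxide | [C-]#[O+] | starting material
9 | 1-[4-(benzyloxy)-2,6-dihydroxy-3,5-dimethoxyphenyl]-3-[4-(benzyloxy)phenyl]prop-2-yn-1-one | COc1c(O)c(C(=O)C#Cc2ccc(OCc3ccccc3)cc2)c(O)c(OC)c1OCc1ccccc1 | intermediate
10 | (E)-1-[4-(benzyloxy)-2,6-dihydroxy-3,5-dimethoxyphenyl]-3-[4-(benzyloxy)phenyl]-3-(diethylamino)prop-2-en-1-one (drawn as E; either geometry can cyclise) | CCN(CC)/C(=C/C(=O)c1c(O)c(OC)c(OCc2ccccc2)c(OC)c1O)c1ccc(OCc2ccccc2)cc1 | intermediate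
11 | 7,4'-bis(benzyloxy)-5-hydroxy-6,8-dimethoxyflavone | COc1c(OCc2ccccc2)c(OC)c2oc(-c3ccc(OCc4ccccc4)cc3)cc(=O)c2c1O | intermediate
12 | 5,7,4'-tris(benzyloxy)-6,8-dimethoxyflavone | COc1c(OCc2ccccc2)c(OC)c2oc(-c3ccc(OCc4ccccc4)cc3)cc(=O)c2c1OCc1ccccc1 | intermediate
13 | 5,7,4'-tris(benzyloxy)-3-lithio-6,8-dimethoxyflavone | COc1c(OCc2ccccc2)c(OC)c2oc(-c3ccc(OCc4ccccc4)cc3)c([Li])c(=O)c2c1OCc1ccccc1 | intermediate
14 | dimethyl [5,7,4'-tris(benzyloxy)-6,8-dimethoxyflavon-3-yl]boronate | COc1c(OCc2ccccc2)c(OC)c2oc(-c3ccc(OCc4ccccc4)cc3)c(B(OC)OC)c(=O)c2c1OCc1ccccc1 | intermediate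
15 | 5,7,4'-tris(benzyloxy)-3-hydroxy-6,8-dimethoxyflavone | COc1c(OCc2ccccc2)c(OC)c2oc(-c3ccc(OCc4ccccc4)cc3)c(O)c(=O)c2c1OCc1ccccc1 | intermediate
16 | 5,7,4'-tris(benzyloxy)-3,6,8-trimethoxyflavone | COc1c(OCc2ccccc2)c(OC)c2oc(-c3ccc(OCc4ccccc4)cc3)c(OC)c(=O)c2c1OCc1ccccc1 | intermediate
17 | 5,7,4'-trihydroxy-3,6,8-trimethoxyflavone (CNP0291409.0) | COc1c(O)c(OC)c2oc(-c3ccc(O)cc3)c(OC)c(=O)c2c1O | target

**Count and risks**

Total step count: 10. Longest linear sequence: 10 steps (1 to 17); compounds 7 and 8 enter at step 6.

Steps most likely to fail: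

1. Step 6. Oxidative addition at the doubly ortho-substituted, electron-rich C–I bond may be slow. Hydrodeiodination, non-carbonylative alkynylation with benzofuran closure, or capture of the acyl complex by diethylamine or phenoxide could then take over. The fallback sets out from 5 and comes back at 11. Resorcinol 5 would be C-acetylated at its only free position (AcOH, BF3·OEt2, 60 °C, Friedel–Crafts acylation, watching the benzyl ether) to 1-[4-(benzyloxy)-2,6-dihydroxy-3,5-dimethoxyphenyl]ethan-1-one F1. Claisen–Schmidt condensation with purchased 4-(benzyloxy)benzaldehyde (KOH, EtOH, rt) would give the chalcone (E)-1-[4-(benzyloxy)-2,6-dihydroxy-3,5-dimethoxyphenyl]-3-[4-(benzyloxy)phenyl]prop-2-en-1-one F2. Oxidative cyclisation with catalytic I2 in DMSO at 120 °C would then deliver flavone 11.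

2. Step 8. The amide base may add to C2 and open the pyranone, benzylic deprotonation with Wittig rearrangement of a benzyl ether may compete, or borate capture may be incomplete so that 12 is returned. The fallback sets out from 12 and comes back at 15. Epoxidation of the C2=C3 bond with dimethyldioxirane (acetone/CH2Cl2, 0 °C) would give racemic 5,7-bis(benzyloxy)-2-[4-(benzyloxy)phenyl]-6,8-dimethoxy-2,3-epoxychroman-4-one F3. Acid-mediated opening and tautomerisation (cat. p-TsOH, CH2Cl2, rt) would then give flavonol 15.

3. Step 3. The sequence may stall after the first borylation, or protodebromination and protodeboronation may erode the bis-boronate at the methoxy-flanked positions. The fallback sets out from 3 and comes back at 5. Both C–Br bonds would be converted directly to C–OH by palladium-catalysed hydroxylation with KOH (Pd2(dba)3, tBuXPhos, KOH, 1,4-dioxane/H2O, 100 °C), a C–O coupling that bypasses boronate 4 and makes no new compound (entry F0).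

**Further compounds**

F1 | step 6 | 1-[4-(benzyloxy)-2,6-dihydroxy-3,5-dimethoxyphenyl]ethan-1-one | COc1c(O)c(C(C)=O)c(O)c(OC)c1OCc1ccccc1
F2 | step 6 | (E)-1-[4-(benzyloxy)-2,6-dihydroxy-3,5-dimethoxyphenyl]-3-[4-(benzyloxy)phenyl]prop-2-en-1-one | COc1c(O)c(C(=O)/C=C/c2ccc(OCc3ccccc3)cc2)c(O)c(OC)c1OCc1ccccc1
F3 | step 8 | racemic 5,7-bis(benzyloxy)-2-[4-(benzyloxy)phenyl]-6,8-dimethoxy-2,3-epoxychroman-4-one (cis-fused epoxide, one enantiomer drawn) | COc1c(OCc2ccccc2)c(OC)c2O[C@]3(c4ccc(OCc5ccccc5)cc4)O[C@@H]3C(=O)c2c1OCc1ccccc1
F0 | step 3 | none | none
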